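**Retrosynthetic overview**

1. The C18 senecioate and the C15 acid are installed last, by acylation and by oxidation of a silyl-protected C15 alcohol. Before that, the C3 carbonyl and the C5=C6 alkene of the key product are removed by tosylhydrazone reduction and OH-directed hydrogenation, which sets 5-H.
2. Key disconnection, C7–C8 of ring B: SmI2 joins two electrophilic carbons, the C8 methyl-ketone carbon and C7, the δ-terminus of the ring-A dienone O=C3–C4(CH3)=C5–C6=C7. The samarium dienolate left behind is then captured by formaldehyde at C4. One operation should give ring B, two C–C bonds, C18 and the stereocentres C8 and C4.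
3. Enabling feature: the 3-vinylcyclohex-2-enone of ring A. C7 is the only acceptor carbon that C8 can reach through C8–C9–C10–C5–C6–C7 as a six-membered ring, the axial C10 methyl directs both new centres, and the dienone stores the enolate needed for the quaternary C4.
4. The precursor comes from 2-methylcyclohexane-1,3-dione by Stork–Danheiser chemistry. C9–C10 is made by iridium-catalysed branched allylation with a carbonate from (R)-citronellol, which brings C8, C9 and C11–C17 including C13; vinyl addition and Wacker oxidation follow.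
5. Ring order: ring A is bought as the dione; ring B is closed in step 8.

Key step: step 8

Remark on the chemistry: the target is read as (4S,5S,8S,9S,10R,13R), an ent-labdane with the equatorial CH2O group (C18) on C4; ent-labdane numbering is used throughout (ring A = C1–C5, C10; ring B = C5–C10; C17 on C8, C20 on C10).

**Route**

Step 1
Reactants: 1 2-methylcyclohexane-1,3-dione; 2 2-methylpropan-1-ol
Product: 3 3-isobutoxy-2-methylcyclohex-2-en-1-one
Conditions: TsOH·H2O (cat.), toluene, reflux, Dean–Stark trap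
Reagents that add atoms: 2-methylpropan-1-ol (2), CC(C)CO
Why: Acid-catalysed condensation of the vinylogous acid with the alcohol (vinylogous ester formation) with azeotropic removal of water; no stereocentre is formed.

Step 2
Reactants: 3 3-isobutoxy-2-methylcyclohex-2-en-1-one; 4 iodomethane
Product: 5 (±)-3-isobutoxy-2,6-dimethylcyclohex-2-en-1-one
Conditions: LDA, THF, −78 °C; MeI, −78 → 0 °C
Reagents that add atoms: iodomethane (4), CI
Why: Kinetic deprotonation at the α′ carbon (future C10) and SN2 methylation, the first alkylation of a Stork–Danheiser sequence; the racemic centre becomes planar again in step 5.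

Step 3
Reactants: 6 (R)-citronellol; 7 tert-butyl(chloro)diphenylsilane
Product: 8 TBDPS ether of (R)-citronellol
Conditions: imidazole, DMF, 0 °C → rt
Reagents that add atoms: tert-butyl(chloro)diphenylsilane (7), CC(C)(C)[Si](Cl)(c1ccccc1)c1ccccc1
Why: Silylation of the primary alcohol gives an ether that should survive the organometallic, acidic and reducing steps up to step 12 and leaves the C13 stereocentre (C3 of citronellol) untouched.

Step 4
Reactants: 8 TBDPS ether of (R)-citronellol; 9 allyl methyl carbonate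
Product: 10 (2E,6R)-allylic methyl carbonate
Conditions: second-generation Hoveyda–Grubbs catalyst, RuCl2(H2IMes)(=CH–C6H4-2-O-i-Pr) (5 mol%), CH2Cl2, 40 °C
Reagents that add atoms: allyl methyl carbonate (9), C=CCOC(=O)OC
Why: Olefin cross-metathesis exchanges the trisubstituted isopropylidene terminus for the CH–CH2OCO2Me unit with loss of volatile 2-methylpropene and should favour the E alkene needed for the allylation.

Step 5
Reactants: 5 (±)-3-isobutoxy-2,6-dimethylcyclohex-2-en-1-one; 10 (2E,6R)-allylic methyl carbonate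
Product: 11 (6S,3′R)-branched allylation product
Conditions: 5, LDA, THF, −78 °C; BaI2 (0.5 equiv); then 10, [Ir(cod)Cl]2 (2 mol%), BINOL-derived N,N-bis(1-phenylethyl)phosphoramidite (4 mol%, the enantiomer that gives (R) at the allylic carbon), THF, 0 °C → rt
Reagents that add atoms: allylic carbonate 10, COC(=O)OC/C=C/CC[C@@H](C)CCO[Si](c1ccccc1)(c1ccccc1)C(C)(C)C
Why: Iridium-catalysed branched-selective allylic alkylation (Tsuji–Trost type) of an unstabilised, tetrasubstituted cyclic ketone enolate, a known way to vicinal quaternary and tertiary centres: the chiral iridium–allyl complex should fix C9 as (R) and select the enolate face that makes C10 (S), so that one catalyst sets both centres and the racemic centre of 5 is erased.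

Step 6
Reactants: 11 (6S,3′R)-branched allylation product; 12 vinylmagnesium bromide
Product: 14 3-vinyl dienone, via tertiary carbinol 13 (not isolated)
Conditions: CeCl3, THF, −78 → 0 °C; then 1 M HCl, THF, 0 °C
Reagents that add atoms: vinylmagnesium bromide (12), C=C[Mg]Br
Why: Stork–Danheiser transposition: 1,2-addition of the vinyl organocerium to the vinylogous ester carbonyl (C5) and acid-induced loss of isobutanol from carbinol 13 give the 3-vinyl enone, in which C7 is the δ-terminus of the dienone, without touching C9 and C10.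

Step 7
Reactants: 14 3-vinyl dienone
Product: 15 dienone methyl ketone
Conditions: PdCl2 (10 mol%), CuCl (1 equiv), O2 (1 atm), DMF–H2O (7:1), rt
Reagents that add atoms: water, O
Why: Wacker–Tsuji oxidation converts the isolated monosubstituted alkene in the Markovnikov sense into the C8 methyl ketone, while the conjugated, electron-poor vinyl group of the dienone should stay inert.

Step 8
Reactants: 15 dienone methyl ketone; 16 formaldehyde
Product: 18 bicyclic hydroxymethyl ketone diol, via samarium dienolate 17 (not isolated)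
Conditions: SmI2 (2.5 equiv), HMPA (10 equiv), THF, −78 °C, slow addition of 15; then monomeric CH2O in THF, −78 → −40 °C; aq. NH4Cl
Reagents that add atoms: formaldehyde (16), C=O
Why: Proposed new method: two electrons from SmI2 (activated by HMPA) reduce 15; whether the first electron enters the C8 ketone (ketyl) or the dienone, both paths lead to a bond between C8 and C7, the δ-terminus of O=C3–C4=C5–C6=C7, and the second electron leaves a trivalent-samarium dienolate (O–C3=C4–C5=C6) that adds to formaldehyde at C4 through a closed six-membered aldol transition state. The closest known reaction types are the SmI2 ketyl–olefin (carbonyl–alkene) reductive cyclisation onto Michael acceptors, its electroreductive counterpart, and the aldol capture of samarium enolates formed in such cyclisations; new here are the vinylogous mode onto a dienone and the capture of the dienolate at its α-carbon. Ring B closes in the 6-endo-trig mode on the terminal vinyl carbon C7; attack at C6 (5-exo) would give an unstabilised primary radical and attack at C5 a four-membered ring, so the polarisation of the dienone, with the C4 methyl disfavouring the s-cis vinyl rotamer, should secure the regiochemistry. C8 is set in a half-chair in which the C9 chain is pseudo-equatorial and the samarium-bound oxygen, made bulky by HMPA, avoids the syn-axial C10 methyl, so the C8 methyl becomes axial and the hydroxyl equatorial; C9 and C10 are carried over unchanged. C4 is set by approach of formaldehyde anti to the axial C10 methyl, which places CH2OH equatorial and the C4 methyl syn to C20. The step needs reduction without a proton source so that the dienolate survives, which the slow addition of 15 to excess SmI2–HMPA at low temperature and the absence of acidic groups in 15 are meant to secure.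

Step 9
Reactants: 18 bicyclic hydroxymethyl ketone diol
Product: 20 3-deoxo diol, via tosylhydrazone 19 (not isolated)
Conditions: TsNHNH2, EtOH, 70 °C; evaporate; catecholborane, CHCl3, 0 °C → rt; NaOAc·3H2O, reflux
Reagents that add atoms: none
Why: Caglioti-type deoxygenation (tosylhydrazone, then catecholborane) removes the C3 carbonyl under near-neutral conditions that spare the tertiary alcohol, the silyl ether and the C5=C6 alkene, which cannot migrate because C4 is quaternary.

Step 10
Reactants: 20 3-deoxo diol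
Product: 21 trans-decalin diol
Conditions: H2 (1 atm), [Ir(cod)(PCy3)(py)]PF6 (5 mol%), CH2Cl2, rt
Reagents that add atoms: none
Why: Hydroxyl-directed homogeneous hydrogenation: the C18 and C8 hydroxyl groups lie on the face opposite to the two axial methyl groups and should guide iridium to deliver hydrogen to C5 from that face, which gives the trans ring fusion (5-H anti to C20).

Step 11
Reactants: 21 trans-decalin diol; 22 3-methylbut-2-enoyl chloride
Product: 23 C18 senecioate
Conditions: pyridine, DMAP (cat.), CH2Cl2, 0 °C → rt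
Reagents that add atoms: 3-methylbut-2-enoyl chloride (22), CC(C)=CC(=O)Cl
Why: Acylation of the primary (neopentyl) C18 hydroxyl with the acid chloride, the tertiary C8 hydroxyl being unreactive; pyridine at low temperature is used to limit deconjugation of the enoate through a vinylketene.

Step 12
Reactants: 23 C18 senecioate
Product: 24 C15 alcohol
Conditions: HF·pyridine, THF, 0 °C → rt
Reagents that add atoms: none
Why: Fluoride cleavage of the silicon–oxygen bond frees the C15 alcohol without affecting the enoate or the tertiary alcohol.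

Step 13
Reactants: 24 C15 alcohol
Product: 25 target acid
Conditions: TEMPO (20 mol%), PhI(OAc)2 (2.5 equiv), MeCN–H2O (pH 7 buffer), rt
Reagents that add atoms: water, O
Why: Oxoammonium (TEMPO) oxidation takes the primary alcohol through the aldehyde hydrate to the carboxylic acid, leaving the tertiary alcohol and the senecioate untouched.

**Compound list**

1 | 2-methylcyclohexane-1,3-dione | CC1C(=O)CCCC1=O | starting material
2 | 2-methylpropan-1-ol (isobutanol) | CC(C)CO | starting material
3 | 3-isobutoxy-2-methylcyclohex-2-en-1-one | CC1=C(OCC(C)C)CCCC1=O | intermediate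
4 | iodomethane | CI | starting material
5 | (±)-3-isobutoxy-2,6-dimethylcyclohex-2-en-1-one | CC1CCC(OCC(C)C)=C(C)C1=O | intermediate
6 | (R)-citronellol, (3R)-3,7-dimethyloct-6-en-1-ol | C[C@H](CCC=C(C)C)CCO | starting material
7 | tert-butyl(chloro)diphenylsilane | CC(C)(C)[Si](Cl)(c1ccccc1)c1ccccc1 | starting material
8 | tert-butyl{[(3R)-3,7-dimethyloct-6-en-1-yl]oxy}diphenylsilane | C[C@H](CCC=C(C)C)CCO[Si](c1ccccc1)(c1ccccc1)C(C)(C)C | intermediate
9 | allyl methyl carbonate | C=CCOC(=O)OC | starting material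
10 | (2E,6R)-8-{[tert-butyl(diphenyl)silyl]oxy}-6-methyloct-2-en-1-yl methyl carbonate | COC(=O)OC/C=C/CC[C@@H](C)CCO[Si](c1ccccc1)(c1ccccc1)C(C)(C)C | intermediate
11 | (6S)-6-[(3R,6R)-8-{[tert-butyl(diphenyl)silyl]oxy}-6-methyloct-1-en-3-yl]-3-isobutoxy-2,6-dimethylcyclohex-2-en-1-one | O=C1C(C)=C(OCC(C)C)CC[C@@]1(C)[C@@H](C=C)CC[C@@H](C)CCO[Si](c1ccccc1)(c1ccccc1)C(C)(C)C | intermediate
12 | vinylmagnesium bromide | C=C[Mg]Br | starting material
13 | (6S)-6-[(3R,6R)-8-{[tert-butyl(diphenyl)silyl]oxy}-6-methyloct-1-en-3-yl]-1-ethenyl-3-isobutoxy-2,6-dimethylcyclohex-2-en-1-ol (C1 epimers, formed as the bromomagnesium alkoxide) | OC1(C=C)C(C)=C(OCC(C)C)CC[C@@]1(C)[C@@H](C=C)CC[C@@H](C)CCO[Si](c1ccccc1)(c1ccccc1)C(C)(C)C | intermediate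
14 | (4S)-4-[(3R,6R)-8-{[tert-butyl(diphenyl)silyl]oxy}-6-methyloct-1-en-3-yl]-3-ethenyl-2,4-dimethylcyclohex-2-en-1-one | O=C1CC[C@@](C)([C@@H](C=C)CC[C@@H](C)CCO[Si](c2ccccc2)(c2ccccc2)C(C)(C)C)C(C=C)=C1C | intermediate
15 | (4S)-4-[(3S,6R)-8-{[tert-butyl(diphenyl)silyl]oxy}-6-methyl-2-oxooctan-3-yl]-3-ethenyl-2,4-dimethylcyclohex-2-en-1-one | O=C1CC[C@@](C)([C@@H](C(C)=O)CC[C@@H](C)CCO[Si](c2ccccc2)(c2ccccc2)C(C)(C)C)C(C=C)=C1C | intermediate
16 | formaldehyde (monomer, from paraformaldehyde) | C=O | starting material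
17 | diiodosamarium C8-alkoxide C3-dienolate of the cyclised product (O–C3=C4–C5=C6), before capture of formaldehyde | I[Sm](I)OC1=C(C)C2=CC[C@](C)(O[Sm](I)I)[C@@H](CC[C@@H](C)CCO[Si](c3ccccc3)(c3ccccc3)C(C)(C)C)[C@]2(C)CC1 | intermediate
18 | (1S,4aS,5S,6S)-5-[(3R)-5-{[tert-butyl(diphenyl)silyl]oxy}-3-methylpentyl]-6-hydroxy-1-(hydroxymethyl)-1,4a,6-trimethyl-3,4,4a,5,6,7-hexahydronaphthalen-2(1H)-one | OC[C@@]1(C)C(=O)CC[C@]2(C)C1=CC[C@](C)(O)[C@H]2CC[C@@H](C)CCO[Si](c3ccccc3)(c3ccccc3)C(C)(C)C | intermediate
19 | 4-methylbenzenesulfonohydrazone of 18 at C3 | OC[C@@]1(C)C(=NNS(=O)(=O)c3ccc(C)cc3)CC[C@]2(C)C1=CC[C@](C)(O)[C@H]2CC[C@@H](C)CCO[Si](c4ccccc4)(c4ccccc4)C(C)(C)C | intermediate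
20 | (1S,2S,5S,8aS)-1-[(3R)-5-{[tert-butyl(diphenyl)silyl]oxy}-3-methylpentyl]-5-(hydroxymethyl)-2,5,8a-trimethyl-1,2,3,5,6,7,8,8a-octahydronaphthalen-2-ol | OC[C@@]1(C)CCC[C@]2(C)C1=CC[C@](C)(O)[C@H]2CC[C@@H](C)CCO[Si](c3ccccc3)(c3ccccc3)C(C)(C)C | intermediate
21 | (1S,2S,4aS,5S,8aR)-1-[(3R)-5-{[tert-butyl(diphenyl)silyl]oxy}-3-methylpentyl]-5-(hydroxymethyl)-2,5,8a-trimethyldecahydronaphthalen-2-ol | OC[C@@]1(C)CCC[C@]2(C)[C@@H]1CC[C@](C)(O)[C@H]2CC[C@@H](C)CCO[Si](c3ccccc3)(c3ccccc3)C(C)(C)C | intermediate
22 | 3-methylbut-2-enoyl chloride (senecioyl chloride) | CC(C)=CC(=O)Cl | starting material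
23 | [(1S,4aR,5S,6S,8aS)-5-[(3R)-5-{[tert-butyl(diphenyl)silyl]oxy}-3-methylpentyl]-6-hydroxy-1,4a,6-trimethyldecahydronaphthalen-1-yl]methyl 3-methylbut-2-enoate | CC(C)=CC(=O)OC[C@@]1(C)CCC[C@]2(C)[C@@H]1CC[C@](C)(O)[C@H]2CC[C@@H](C)CCO[Si](c3ccccc3)(c3ccccc3)C(C)(C)C | intermediate
24 | [(1S,4aR,5S,6S,8aS)-6-hydroxy-5-[(3R)-5-hydroxy-3-methylpentyl]-1,4a,6-trimethyldecahydronaphthalen-1-yl]methyl 3-methylbut-2-enoate | CC(C)=CC(=O)OC[C@@]1(C)CCC[C@]2(C)[C@@H]1CC[C@](C)(O)[C@H]2CC[C@@H](C)CCO | intermediate
25 | (3R)-5-[(1S,2S,4aS,5S,8aR)-2-hydroxy-2,5,8a-trimethyl-5-{[(3-methylbut-2-enoyl)oxy]methyl}decahydronaphthalen-1-yl]-3-methylpentanoic acid | CC(C)=CC(=O)OC[C@@]1(C)CCC[C@]2(C)[C@@H]1CC[C@](C)(O)[C@H]2CC[C@@H](C)CC(=O)O | target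

**Step count and risks**

Total steps: 13. Longest linear sequence: 11 (steps 1, 2, 5–13; the branch through steps 3 and 4 is equally long).

Steps most likely to fail:

1. Step 8 (proposed new method). What may go wrong: reductive dimerisation or simple protonation of the dienone radical anion instead of ring closure, poor facial selectivity at C8, or capture of the dienolate at oxygen or at C6 instead of C4. Fallback with known reactions, setting out from 11 and returning at 21: Wacker–Tsuji oxidation of 11 (PdCl2, CuCl, O2) gives the vinylogous-ester methyl ketone F1. Wittig methylenation (Ph3P=CH2) gives the isopropenyl compound F2. Stork–Danheiser transposition with allylmagnesium bromide and CeCl3, then dilute HCl, gives the 3-allyl enone F3. Ring-closing metathesis (second-generation Grubbs catalyst) joins the allyl terminus C7 to the isopropenyl carbon C8 and gives the C7=C8 octalone F4, the same C7–C8 bond now made as an alkene. Birch reductive hydroxymethylation (Li, NH3, t-BuOH; then CH2O) should set 5-H trans and the equatorial C18 and give the hydroxymethyl ketone F5. Caglioti-type reduction (TsNHNH2; catecholborane) gives the C7=C8 alkenol F6. Mukaiyama hydration (Mn(dpm)3, PhSiH3, O2; then PPh3) should place the C8 hydroxyl anti to the C10 methyl and give 21.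

2. Step 5. What may go wrong: selection of the wrong enolate face relative to the catalyst-fixed C9 (wrong relative configuration at C9/C10), or linear instead of branched allylation. Fallback, setting out from 5 and 10 and returning at 15: the ligand antipode is used so that C10 is still (S) and the error sits at the epimerisable C9. The allylation then gives the (6S,3′S) product F7, which under the conditions of steps 6 and 7 gives the C9-epimeric dienone F8 and the C9-epimeric methyl ketone F9. In F9 the C9–H is α to the new ketone and is equilibrated with catalytic KOt-Bu (t-BuOH–THF, 0 °C); 15 is separated and F9 recycled.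

3. Step 6. What may go wrong: no 1,2-addition at the hindered vinylogous ester carbonyl next to the quaternary C10 (deprotonation at the γ-carbon and recovery of 11 instead). Fallback, setting out from 11 and returning at 14: the smaller, less basic ethynylmagnesium bromide with CeCl3, then dilute HCl, gives the 3-ethynyl enone F10. Semihydrogenation over Pd/CaCO3 poisoned with Pb(OAc)2 and quinoline (1 atm H2) gives 14.

**Further compounds**

F1 | step 8 | (6S)-6-[(3S,6R)-8-{[tert-butyl(diphenyl)silyl]oxy}-6-methyl-2-oxooctan-3-yl]-3-isobutoxy-2,6-dimethylcyclohex-2-en-1-one | O=C1C(C)=C(OCC(C)C)CC[C@@]1(C)[C@@H](C(C)=O)CC[C@@H](C)CCO[Si](c1ccccc1)(c1ccccc1)C(C)(C)C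
F2 | step 8 | (6S)-6-[(3R,6R)-8-{[tert-butyl(diphenyl)silyl]oxy}-2,6-dimethyloct-1-en-3-yl]-3-isobutoxy-2,6-dimethylcyclohex-2-en-1-one | O=C1C(C)=C(OCC(C)C)CC[C@@]1(C)[C@@H](C(C)=C)CC[C@@H](C)CCO[Si](c1ccccc1)(c1ccccc1)C(C)(C)C
F3 | step 8 | (4S)-4-[(3R,6R)-8-{[tert-butyl(diphenyl)silyl]oxy}-2,6-dimethyloct-1-en-3-yl]-2,4-dimethyl-3-(prop-2-en-1-yl)cyclohex-2-en-1-one | O=C1CC[C@@](C)([C@@H](C(C)=C)CC[C@@H](C)CCO[Si](c2ccccc2)(c2ccccc2)C(C)(C)C)C(CC=C)=C1C
F4 | step 8 | (4aS,5R)-5-[(3R)-5-{[tert-butyl(diphenyl)silyl]oxy}-3-methylpentyl]-1,4a,6-trimethyl-4,4a,5,8-tetrahydronaphthalen-2(3H)-one | O=C1CC[C@]2(C)C(CC=C(C)[C@H]2CC[C@@H](C)CCO[Si](c3ccccc3)(c3ccccc3)C(C)(C)C)=C1C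
F5 | step 8 | (1S,4aS,5R,8aS)-5-[(3R)-5-{[tert-butyl(diphenyl)silyl]oxy}-3-methylpentyl]-1-(hydroxymethyl)-1,4a,6-trimethyl-3,4,4a,5,8,8a-hexahydronaphthalen-2(1H)-one | OC[C@@]1(C)C(=O)CC[C@]2(C)[C@@H]1CC=C(C)[C@H]2CC[C@@H](C)CCO[Si](c3ccccc3)(c3ccccc3)C(C)(C)C
F6 | step 8 | [(1S,4aS,5R,8aS)-5-[(3R)-5-{[tert-butyl(diphenyl)silyl]oxy}-3-methylpentyl]-1,4a,6-trimethyl-1,2,3,4,4a,5,8,8a-octahydronaphthalen-1-yl]methanol | OC[C@@]1(C)CCC[C@]2(C)[C@@H]1CC=C(C)[C@H]2CC[C@@H](C)CCO[Si](c3ccccc3)(c3ccccc3)C(C)(C)C
F7 | step 5 | (6S)-6-[(3S,6R)-8-{[tert-butyl(diphenyl)silyl]oxy}-6-methyloct-1-en-3-yl]-3-isobutoxy-2,6-dimethylcyclohex-2-en-1-one | O=C1C(C)=C(OCC(C)C)CC[C@@]1(C)[C@H](C=C)CC[C@@H](C)CCO[Si](c1ccccc1)(c1ccccc1)C(C)(C)C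
F8 | step 5 | (4S)-4-[(3S,6R)-8-{[tert-butyl(diphenyl)silyl]oxy}-6-methyloct-1-en-3-yl]-3-ethenyl-2,4-dimethylcyclohex-2-en-1-one | O=C1CC[C@@](C)([C@H](C=C)CC[C@@H](C)CCO[Si](c2ccccc2)(c2ccccc2)C(C)(C)C)C(C=C)=C1C
F9 | step 5 | (4S)-4-[(3R,6R)-8-{[tert-butyl(diphenyl)silyl]oxy}-6-methyl-2-oxooctan-3-yl]-3-ethenyl-2,4-dimethylcyclohex-2-en-1-one | O=C1CC[C@@](C)([C@H](C(C)=O)CC[C@@H](C)CCO[Si](c2ccccc2)(c2ccccc2)C(C)(C)C)C(C=C)=C1C
F10 | step 6 | (4S)-4-[(3R,6R)-8-{[tert-butyl(diphenyl)silyl]oxy}-6-methyloct-1-en-3-yl]-3-ethynyl-2,4-dimethylcyclohex-2-en-1-one | O=C1CC[C@@](C)([C@@H](C=C)CC[C@@H](C)CCO[Si](c2ccccc2)(c2ccccc2)C(C)(C)C)C(C#C)=C1C
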